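**Retrosynthetic overview**

1. Target ⇐ global desilylation ⇐ C8=C9 Horner–Wadsworth–Emmons union of a C1–C8 trienoate phosphonate (already carrying the cyclohexyl ester) with a C9–C23 (Z)-3-chloroenal, itself made from an ynal by anti-hydrochlorination.
2. C9–C23 ⇐ C16–C17 Cornforth aldol of a C9–C16 methyl ketone with a C17–C23 α-chloroaldehyde, then 1,3-syn reduction (C15).
3. Key bond: C18–Cl, formed by SOMO (enamine radical-cation) α-chlorination of a β-siloxy aldehyde; this chloride then controls C17 and, through it, C15.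
4. C9–C16 ⇐ Sharpless epoxide of crotyl alcohol, alkynylalane opening (C12, C13), Felkin addition of 1-ethoxyvinyllithium (C14); C17–C23 ⇐ Mukaiyama aldol of pentenal (C19).
5. Rings: a transient oxirane (formed in step 1, opened in step 2); the only ring of the target, the cyclohexane, is formed once by an enantioselective Diels–Alder reaction (step 15) and then cis-dihydroxylated.

Assumption: 3,3-dimethoxyprop-1-yne is taken as purchasable; locants C1–C23 (C1 = ester carbonyl) and C1′–C6′ (C1′ bears CO2H) are those of the target, and the SMILES are authoritative for configuration.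

**Route**

Step 1
Reactants: 1 (E)-but-2-en-1-ol
Product: 2 [(2S,3S)-3-methyloxiran-2-yl]methanol
Conditions: Ti(OiPr)4 (5 mol%), L-(+)-DET (7.5 mol%), t-BuOOH, 4 Å MS, CH2Cl2, −20 °C
Reagents that add atoms: tert-butyl hydroperoxide, CC(C)(C)OO
Why: Katsuki–Sharpless asymmetric epoxidation; the L-tartrate–titanium complex delivers oxygen to one face of the E-allylic alcohol and sets both epoxide carbons (future C13 and, after inversion, C12).

Step 2
Reactants: 2 [(2S,3S)-3-methyloxiran-2-yl]methanol; 3 3,3-dimethoxyprop-1-yne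
Product: 5 (2R,3S)-6,6-dimethoxy-3-methylhex-4-yne-1,2-diol, via alkynylalane 4 (not isolated)
Conditions: 3, n-BuLi, toluene, 0 °C; Et2AlCl; then 2, 0 °C → rt; Rochelle salt
Reagents that add atoms: none
Why: Alkynylalane opening of a 2,3-epoxy alcohol (Nozaki–Oshima type); the aluminium alkoxide directs SN2 attack to C3 with inversion, which gives the 1,2-diol with C12-Me and C13-OH syn.

Step 3
Reactants: 5 (2R,3S)-6,6-dimethoxy-3-methylhex-4-yne-1,2-diol
Product: 6 (2R,3S)-6,6-dimethoxy-3-methyl-1,2-bis(triethylsilyloxy)hex-4-yne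
Conditions: Et3SiCl, imidazole, DMAP (cat.), CH2Cl2, 0 °C → rt
Reagents that add atoms: chlorotriethylsilane, CC[Si](Cl)(CC)CC
Why: Standard silylation of both hydroxyls; no stereocentre is touched.

Step 4
Reactants: 6 (2R,3S)-6,6-dimethoxy-3-methyl-1,2-bis(triethylsilyloxy)hex-4-yne
Product: 7 (2R,3S)-6,6-dimethoxy-3-methyl-2-(triethylsilyloxy)hex-4-ynal
Conditions: (COCl)2, DMSO, CH2Cl2, −78 → −40 °C; Et3N, −78 → 0 °C
Reagents that add atoms: none
Why: Swern oxidation applied directly to a primary TES ether; chlorodimethylsulfonium cleaves only the unhindered primary Si–O bond and oxidises that carbon to the aldehyde, while the secondary TES ether stays.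

Step 5
Reactants: 7 (2R,3S)-6,6-dimethoxy-3-methyl-2-(triethylsilyloxy)hex-4-ynal; 8 ethyl vinyl ether
Product: 11 (3R,4R,5S)-3-(tert-butyldimethylsilyloxy)-8,8-dimethoxy-5-methyl-4-(triethylsilyloxy)oct-6-yn-2-one, via 1-ethoxyvinyllithium 9 (not isolated), via silylated enol ether adduct 10 (not isolated)
Conditions: 8, t-BuLi, THF, −78 → 0 °C; 7, −78 °C; TBSOTf, 2,6-lutidine, −78 → −20 °C; 0.1 M HCl, THF, 0 °C
Reagents that add atoms: tert-butyldimethylsilyl triflate, CC(C)(C)[Si](C)(C)OS(=O)(=O)C(F)(F)F; water, O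
Why: Felkin–Anh (polar, non-chelated) 1,2-addition of an acyl-anion equivalent places the new C14 oxygen anti to the C13 siloxy group; the alkoxide is silylated in the flask and the enol ether, far more acid-labile than the propargylic acetal, is hydrolysed to the methyl ketone.

Step 6
Reactants: 12 methyl acetate; 13 (E)-pent-2-enal
Product: 15 methyl (3R,4E)-3-hydroxyhept-4-enoate, via ketene silyl acetal 14 (not isolated)
Conditions: 12, LDA, Me3SiCl, THF, −78 °C; then 13, Carreira Ti(IV)–binaphthyl Schiff-base catalyst (2 mol%, enantiomer giving 3R), Et2O, −10 °C; 1 M HCl, THF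
Reagents that add atoms: none
Why: Catalytic asymmetric Mukaiyama acetate aldol (Carreira), which works well with enals; the chiral titanium complex selects the aldehyde face and sets C19.

Step 7
Reactants: 15 methyl (3R,4E)-3-hydroxyhept-4-enoate
Product: 16 methyl (3R,4E)-3-(tert-butyldimethylsilyloxy)hept-4-enoate
Conditions: TBSCl, imidazole, DMF, rt
Reagents that add atoms: tert-butyldimethylsilyl chloride, CC(C)(C)[Si](C)(C)Cl
Why: Standard silyl protection; no stereocentre is touched.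

Step 8
Reactants: 16 methyl (3R,4E)-3-(tert-butyldimethylsilyloxy)hept-4-enoate
Product: 17 (3R,4E)-3-(tert-butyldimethylsilyloxy)hept-4-enal
Conditions: DIBAL-H, CH2Cl2, −78 °C; Rochelle salt
Reagents that add atoms: none
Why: Partial ester reduction; the tetrahedral aluminium hemiacetal is stable at −78 °C and releases the aldehyde only on work-up.

Step 9 (key step)
Reactants: 17 (3R,4E)-3-(tert-butyldimethylsilyloxy)hept-4-enal
Product: 18 (2S,3S,4E)-3-(tert-butyldimethylsilyloxy)-2-chlorohept-4-enal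
Conditions: 5-benzyl-2-tert-butyl-3-methylimidazolidin-4-one·TFA (20 mol%, enantiomer giving 2S), LiCl, Cu(TFA)2 (0.5 equiv), Na2S2O8, H2O, MeCN, 4 °C; used crude
Reagents that add atoms: lithium chloride, [Li+].[Cl-]
Why: MacMillan SOMO-activation α-chlorination; the enamine is oxidised by Cu(II)/persulfate to a 3π-electron radical cation and the C18–Cl bond forms when chloride traps this radical on the enamine face left open by the imidazolidinone, so catalyst control sets C18 anti to the C19 siloxy group.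

Step 10
Reactants: 11 (3R,4R,5S)-3-(tert-butyldimethylsilyloxy)-8,8-dimethoxy-5-methyl-4-(triethylsilyloxy)oct-6-yn-2-one; 18 (2S,3S,4E)-3-(tert-butyldimethylsilyloxy)-2-chlorohept-4-enal
Product: 20 (4S,5R,6R,9R,10R,11S,12E)-6,11-bis(tert-butyldimethylsilyloxy)-10-chloro-9-hydroxy-1,1-dimethoxy-4-methyl-5-(triethylsilyloxy)pentadec-12-en-2-yn-7-one, via lithium enolate 19 (not isolated)
Conditions: 11, LDA, THF, −78 °C; 18, −78 °C, 15 min; AcOH, −78 °C
Reagents that add atoms: none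
Why: Lithium methyl-ketone enolate aldol onto an α-chloroaldehyde; the Cornforth (polar Felkin–Anh) transition state gives the 17,18-anti chlorohydrin, reinforced by the 2,3-anti pattern of 18, and the cold acidic quench prevents epoxide closure.

Step 11
Reactants: 20 (4S,5R,6R,9R,10R,11S,12E)-6,11-bis(tert-butyldimethylsilyloxy)-10-chloro-9-hydroxy-1,1-dimethoxy-4-methyl-5-(triethylsilyloxy)pentadec-12-en-2-yn-7-one
Product: 21 (4S,5R,6S,7S,9R,10R,11S,12E)-6,11-bis(tert-butyldimethylsilyloxy)-10-chloro-1,1-dimethoxy-4-methyl-5-(triethylsilyloxy)pentadec-12-en-2-yne-7,9-diol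
Conditions: Et2BOMe, NaBH4, THF/MeOH 4:1, −78 °C; AcOH; MeOH co-evaporation
Reagents that add atoms: none
Why: Narasaka–Prasad reduction; the six-membered boron chelate of the β-hydroxy ketone takes hydride axially and gives the 1,3-syn diol, setting C15 (also anti to C14).

Step 12
Reactants: 21 (4S,5R,6S,7S,9R,10R,11S,12E)-6,11-bis(tert-butyldimethylsilyloxy)-10-chloro-1,1-dimethoxy-4-methyl-5-(triethylsilyloxy)pentadec-12-en-2-yne-7,9-diol
Product: 22 (4S,5R,6S,7S,9R,10R,11S,12E)-6,7,9,11-tetrakis(tert-butyldimethylsilyloxy)-10-chloro-4-methyl-5-(triethylsilyloxy)pentadec-12-en-2-ynal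
Conditions: TBSOTf, 2,6-lutidine, CH2Cl2, −78 → 0 °C; then Et3SiOTf, 0 °C; H2O
Reagents that add atoms: tert-butyldimethylsilyl triflate, CC(C)(C)[Si](C)(C)OS(=O)(=O)C(F)(F)F; water, O
Why: Silyl triflate protection of both carbinols followed by Fujioka deacetalisation; TESOTf/2,6-lutidine turns the dimethyl acetal into a pyridinium N,O-acetal salt that water converts to the aldehyde without protic acid, so silyl ethers and the chlorohydrin are untouched.

Step 13
Reactants: 22 (4S,5R,6S,7S,9R,10R,11S,12E)-6,7,9,11-tetrakis(tert-butyldimethylsilyloxy)-10-chloro-4-methyl-5-(triethylsilyloxy)pentadec-12-en-2-ynal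
Product: 23 (2Z,4R,5R,6S,7S,9R,10R,11S,12E)-6,7,9,11-tetrakis(tert-butyldimethylsilyloxy)-3,10-dichloro-4-methyl-5-(triethylsilyloxy)pentadeca-2,12-dienal
Conditions: LiCl, AcOH, MeCN, rt
Reagents that add atoms: lithium chloride, [Li+].[Cl-]
Why: Ma–Lu hydrohalogenation of an electron-poor alkyne; chloride adds in conjugate fashion at C11 and the allenolate is protonated anti, which gives the (Z)-3-chloroenal (Cl cis to CHO), i.e. the 10Z vinyl chloride.

Step 14
Reactants: 24 acryloyl chloride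
Product: 25 2,2,2-trifluoroethyl acrylate
Conditions: CF3CH2OH, Et3N, CH2Cl2, 0 °C
Reagents that add atoms: 2,2,2-trifluoroethanol, OCC(F)(F)F
Why: Simple acylation of the alcohol; it provides the activated acrylate needed for the catalytic Diels–Alder reaction with butadiene.

Step 15
Reactants: 25 2,2,2-trifluoroethyl acrylate; 26 buta-1,3-diene
Product: 28 (1S)-cyclohex-3-ene-1-carboxylic acid, via trifluoroethyl ester 27 (not isolated)
Conditions: o-tolyl-oxazaborolidinium triflimide (10 mol%, enantiomer giving 1S), CH2Cl2, 23 °C; then LiOH, THF/H2O, 0 °C; 1 M HCl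
Reagents that add atoms: lithium hydroxide, [Li+].[OH-]
Why: Corey oxazaborolidinium-catalysed enantioselective Diels–Alder reaction forms the only ring and sets C1′ by shielding one face of the coordinated acrylate; the activated ester is then saponified in the same flask.

Step 16
Reactants: 28 (1S)-cyclohex-3-ene-1-carboxylic acid
Product: 29 (1S,3R,4S)-3,4-dihydroxycyclohexane-1-carboxylic acid
Conditions: OsO4 (1 mol%), NMO, acetone/H2O, 0 °C → rt; then TsOH (cat.), MeCN, 40 °C and NaHCO3 extraction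
Reagents that add atoms: N-methylmorpholine N-oxide, C[N+]1([O-])CCOCC1; water, O
Why: Upjohn syn-dihydroxylation sets C3′ and C4′ cis; attack anti to the carboxyl group is only moderately favoured (about 2–3:1 expected), and the unwanted all-cis isomer is removed as its neutral γ-lactone, which the desired isomer (3′-OH trans to CO2H) cannot form.

Step 17
Reactants: 29 (1S,3R,4S)-3,4-dihydroxycyclohexane-1-carboxylic acid
Product: 30 triisopropylsilyl (1S,3R,4S)-4-(tert-butyldimethylsilyloxy)-3-hydroxycyclohexane-1-carboxylate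
Conditions: i-Pr3SiCl, imidazole, DMF, 0 °C; then TBSCl, rt
Reagents that add atoms: chlorotriisopropylsilane, CC(C)[Si](Cl)(C(C)C)C(C)C; tert-butyldimethylsilyl chloride, CC(C)(C)[Si](C)(C)Cl
Why: Chemoselective silylation; TIPSCl takes only the carboxylic acid, and TBSCl then takes the equatorial 4′-OH faster than the axial 3′-OH, which stays free for acylation.

Step 18
Reactants: 30 triisopropylsilyl (1S,3R,4S)-4-(tert-butyldimethylsilyloxy)-3-hydroxycyclohexane-1-carboxylate; 31 (E)-3-iodoprop-2-enoic acid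
Product: 32 triisopropylsilyl (1S,3R,4S)-4-(tert-butyldimethylsilyloxy)-3-{[(2E)-3-iodoprop-2-enoyl]oxy}cyclohexane-1-carboxylate
Conditions: EDC·HCl, DMAP (cat.), CH2Cl2, 0 °C → rt
Reagents that add atoms: none
Why: Steglich esterification acylates the alcohol oxygen, so C3′ keeps its configuration; the neighbouring oxygen is silylated and cannot accept the acyl group.

Step 19
Reactants: 33 (E)-3-methylpent-2-en-4-yn-1-ol
Product: 35 diethyl [(E)-3-methylpent-2-en-4-yn-1-yl]phosphonate, via allylic bromide 34 (not isolated)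
Conditions: PBr3, Et2O, 0 °C; then P(OEt)3, 100 °C
Reagents that add atoms: triethyl phosphite, CCOP(OCC)OCC
Why: Bromination of the primary allylic alcohol followed by a Michaelis–Arbuzov reaction at the primary carbon; the trisubstituted E-alkene is retained.

Step 20
Reactants: 35 diethyl [(E)-3-methylpent-2-en-4-yn-1-yl]phosphonate; 32 triisopropylsilyl (1S,3R,4S)-4-(tert-butyldimethylsilyloxy)-3-{[(2E)-3-iodoprop-2-enoyl]oxy}cyclohexane-1-carboxylate
Product: 37 triisopropylsilyl (1S,3R,4S)-4-(tert-butyldimethylsilyloxy)-3-{[(2E,4E,6E)-8-(diethoxyphosphoryl)-6-methylocta-2,4,6-trienoyl]oxy}cyclohexane-1-carboxylate, via alkenylzirconocene 36 (not isolated)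
Conditions: 35, Cp2Zr(H)Cl, THF, 0 °C → rt; then 32, ZnCl2, Pd(PPh3)4 (5 mol%), THF, rt
Reagents that add atoms: none
Why: Hydrozirconation of the terminal alkyne (syn, Zr at the terminus) followed by Negishi coupling with the E-iodoacrylate; both steps retain alkene geometry and give the 2E,4E,6E-triene.

Step 21
Reactants: 37 triisopropylsilyl (1S,3R,4S)-4-(tert-butyldimethylsilyloxy)-3-{[(2E,4E,6E)-8-(diethoxyphosphoryl)-6-methylocta-2,4,6-trienoyl]oxy}cyclohexane-1-carboxylate; 23 (2Z,4R,5R,6S,7S,9R,10R,11S,12E)-6,7,9,11-tetrakis(tert-butyldimethylsilyloxy)-3,10-dichloro-4-methyl-5-(triethylsilyloxy)pentadeca-2,12-dienal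
Product: 38 persilylated target (triisopropylsilyl ester; 4′-O-TBS; 14,15,17,19-tetra-O-TBS; 13-O-TES)
Conditions: 37, LiHMDS, THF, −78 °C; then 23, −78 → 0 °C
Reagents that add atoms: none
Why: Horner–Wadsworth–Emmons olefination with the vinylogous phosphonate anion, which reacts at C8; reversible addition and oxaphosphetane collapse give the 8E alkene and complete the pentaene.

Step 22
Reactants: 38 persilylated target
Product: 39 target (CNP0353301.1)
Conditions: HF·pyridine, pyridine, THF, 0 °C → rt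
Reagents that add atoms: none
Why: Global fluoride desilylation of the silyl ethers and silyl ester under buffered, non-basic conditions, so the chlorohydrins cannot close to epoxides and the C3′ ester does not migrate.

**Compound list**

1 | (E)-but-2-en-1-ol | C/C=C/CO | starting material
2 | [(2S,3S)-3-methyloxiran-2-yl]methanol | OC[C@@H]1O[C@H]1C | intermediate
3 | 3,3-dimethoxyprop-1-yne | C#CC(OC)OC | starting material
4 | diethyl(3,3-dimethoxyprop-1-yn-1-yl)aluminium | CC[Al](CC)C#CC(OC)OC | intermediate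
5 | (2R,3S)-6,6-dimethoxy-3-methylhex-4-yne-1,2-diol | OC[C@H](O)[C@@H](C)C#CC(OC)OC | intermediate
6 | (2R,3S)-6,6-dimethoxy-3-methyl-1,2-bis(triethylsilyloxy)hex-4-yne | CC[Si](CC)(CC)OC[C@H](O[Si](CC)(CC)CC)[C@@H](C)C#CC(OC)OC | intermediate
7 | (2R,3S)-6,6-dimethoxy-3-methyl-2-(triethylsilyloxy)hex-4-ynal | O=C[C@H](O[Si](CC)(CC)CC)[C@@H](C)C#CC(OC)OC | intermediate
8 | ethyl vinyl ether | C=COCC | starting material
9 | (1-ethoxyvinyl)lithium | [Li]C(=C)OCC | intermediate
10 | (3R,4R,5S)-3-(tert-butyldimethylsilyloxy)-2-ethoxy-8,8-dimethoxy-5-methyl-4-(triethylsilyloxy)oct-1-en-6-yne | C=C(OCC)[C@H](O[Si](C)(C)C(C)(C)C)[C@H](O[Si](CC)(CC)CC)[C@@H](C)C#CC(OC)OC | intermediate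
11 | (3R,4R,5S)-3-(tert-butyldimethylsilyloxy)-8,8-dimethoxy-5-methyl-4-(triethylsilyloxy)oct-6-yn-2-one | CC(=O)[C@H](O[Si](C)(C)C(C)(C)C)[C@H](O[Si](CC)(CC)CC)[C@@H](C)C#CC(OC)OC | intermediate
12 | methyl acetate | CC(=O)OC | starting material
13 | (E)-pent-2-enal | CC/C=C/C=O | starting material
14 | 1-methoxy-1-(trimethylsilyloxy)ethene | C=C(OC)O[Si](C)(C)C | intermediate
15 | methyl (3R,4E)-3-hydroxyhept-4-enoate | CC/C=C/[C@H](O)CC(=O)OC | intermediate
16 | methyl (3R,4E)-3-(tert-butyldimethylsilyloxy)hept-4-enoate | CC/C=C/[C@H](O[Si](C)(C)C(C)(C)C)CC(=O)OC | intermediate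
17 | (3R,4E)-3-(tert-butyldimethylsilyloxy)hept-4-enal | CC/C=C/[C@H](O[Si](C)(C)C(C)(C)C)CC=O | intermediate
18 | (2S,3S,4E)-3-(tert-butyldimethylsilyloxy)-2-chlorohept-4-enal | CC/C=C/[C@H](O[Si](C)(C)C(C)(C)C)[C@H](Cl)C=O | intermediate
19 | lithium enolate of 11 (lithium (3R,4R,5S)-3-(tert-butyldimethylsilyloxy)-8,8-dimethoxy-5-methyl-4-(triethylsilyloxy)oct-1-en-6-yn-2-olate) | [Li]OC(=C)[C@H](O[Si](C)(C)C(C)(C)C)[C@H](O[Si](CC)(CC)CC)[C@@H](C)C#CC(OC)OC | intermediate
20 | (4S,5R,6R,9R,10R,11S,12E)-6,11-bis(tert-butyldimethylsilyloxy)-10-chloro-9-hydroxy-1,1-dimethoxy-4-methyl-5-(triethylsilyloxy)pentadec-12-en-2-yn-7-one | CC/C=C/[C@H](O[Si](C)(C)C(C)(C)C)[C@H](Cl)[C@H](O)CC(=O)[C@H](O[Si](C)(C)C(C)(C)C)[C@H](O[Si](CC)(CC)CC)[C@@H](C)C#CC(OC)OC | intermediate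
21 | (4S,5R,6S,7S,9R,10R,11S,12E)-6,11-bis(tert-butyldimethylsilyloxy)-10-chloro-1,1-dimethoxy-4-methyl-5-(triethylsilyloxy)pentadec-12-en-2-yne-7,9-diol | CC/C=C/[C@H](O[Si](C)(C)C(C)(C)C)[C@H](Cl)[C@H](O)C[C@H](O)[C@H](O[Si](C)(C)C(C)(C)C)[C@H](O[Si](CC)(CC)CC)[C@@H](C)C#CC(OC)OC | intermediate
22 | (4S,5R,6S,7S,9R,10R,11S,12E)-6,7,9,11-tetrakis(tert-butyldimethylsilyloxy)-10-chloro-4-methyl-5-(triethylsilyloxy)pentadec-12-en-2-ynal | CC/C=C/[C@H](O[Si](C)(C)C(C)(C)C)[C@H](Cl)[C@H](O[Si](C)(C)C(C)(C)C)C[C@H](O[Si](C)(C)C(C)(C)C)[C@H](O[Si](C)(C)C(C)(C)C)[C@H](O[Si](CC)(CC)CC)[C@@H](C)C#CC=O | intermediate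
23 | (2Z,4R,5R,6S,7S,9R,10R,11S,12E)-6,7,9,11-tetrakis(tert-butyldimethylsilyloxy)-3,10-dichloro-4-methyl-5-(triethylsilyloxy)pentadeca-2,12-dienal | CC/C=C/[C@H](O[Si](C)(C)C(C)(C)C)[C@H](Cl)[C@H](O[Si](C)(C)C(C)(C)C)C[C@H](O[Si](C)(C)C(C)(C)C)[C@H](O[Si](C)(C)C(C)(C)C)[C@H](O[Si](CC)(CC)CC)[C@@H](C)/C(Cl)=C/C=O | intermediate
24 | acryloyl chloride | C=CC(Cl)=O | starting material
25 | 2,2,2-trifluoroethyl acrylate | C=CC(=O)OCC(F)(F)F | intermediate
26 | buta-1,3-diene | C=CC=C | starting material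
27 | 2,2,2-trifluoroethyl (1S)-cyclohex-3-ene-1-carboxylate | C1=CC[C@@H](C(=O)OCC(F)(F)F)CC1 | intermediate
28 | (1S)-cyclohex-3-ene-1-carboxylic acid | C1=CC[C@@H](C(=O)O)CC1 | intermediate
29 | (1S,3R,4S)-3,4-dihydroxycyclohexane-1-carboxylic acid | O[C@@H]1C[C@@H](C(=O)O)CC[C@@H]1O | intermediate
30 | triisopropylsilyl (1S,3R,4S)-4-(tert-butyldimethylsilyloxy)-3-hydroxycyclohexane-1-carboxylate | O[C@@H]1C[C@@H](C(=O)O[Si](C(C)C)(C(C)C)C(C)C)CC[C@@H]1O[Si](C)(C)C(C)(C)C | intermediate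
31 | (E)-3-iodoprop-2-enoic acid | OC(=O)/C=C/I | starting material
32 | triisopropylsilyl (1S,3R,4S)-4-(tert-butyldimethylsilyloxy)-3-{[(2E)-3-iodoprop-2-enoyl]oxy}cyclohexane-1-carboxylate | I/C=C/C(=O)O[C@@H]1C[C@@H](C(=O)O[Si](C(C)C)(C(C)C)C(C)C)CC[C@@H]1O[Si](C)(C)C(C)(C)C | intermediate
33 | (E)-3-methylpent-2-en-4-yn-1-ol | OC/C=C(C)/C#C | starting material
34 | (E)-5-bromo-3-methylpent-3-en-1-yne | BrC/C=C(C)/C#C | intermediate
35 | diethyl [(E)-3-methylpent-2-en-4-yn-1-yl]phosphonate | CCOP(=O)(OCC)C/C=C(C)/C#C | intermediate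
36 | chlorobis(cyclopentadienyl)[(1E,3E)-5-(diethoxyphosphoryl)-3-methylpenta-1,3-dien-1-yl]zirconium | CCOP(=O)(OCC)C/C=C(C)/C=C/[Zr](Cl)(C1C=CC=C1)C1C=CC=C1 | intermediate
37 | triisopropylsilyl (1S,3R,4S)-4-(tert-butyldimethylsilyloxy)-3-{[(2E,4E,6E)-8-(diethoxyphosphoryl)-6-methylocta-2,4,6-trienoyl]oxy}cyclohexane-1-carboxylate | CCOP(=O)(OCC)C/C=C(C)/C=C/C=C/C(=O)O[C@@H]1C[C@@H](C(=O)O[Si](C(C)C)(C(C)C)C(C)C)CC[C@@H]1O[Si](C)(C)C(C)(C)C | intermediate
38 | persilylated target: triisopropylsilyl ester, 4′-O-TBS, 14,15,17,19-tetra-O-TBS, 13-O-TES, all stereocentres and alkene geometries as in the target | CC/C=C/[C@H](O[Si](C)(C)C(C)(C)C)[C@H](Cl)[C@H](O[Si](C)(C)C(C)(C)C)C[C@H](O[Si](C)(C)C(C)(C)C)[C@H](O[Si](C)(C)C(C)(C)C)[C@H](O[Si](CC)(CC)CC)[C@@H](C)/C(Cl)=C/C=C/C=C(C)/C=C/C=C/C(=O)O[C@@H]1C[C@@H](C(=O)O[Si](C(C)C)(C(C)C)C(C)C)CC[C@@H]1O[Si](C)(C)C(C)(C)C | intermediate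
39 | CNP0353301.1: (1S,3R,4S)-3-{[(2E,4E,6E,8E,10Z,12R,13R,14S,15S,17R,18R,19S,20E)-11,18-dichloro-13,14,15,17,19-pentahydroxy-6,12-dimethyltricosa-2,4,6,8,10,20-hexaenoyl]oxy}-4-hydroxycyclohexane-1-carboxylic acid | CC/C=C/[C@H](O)[C@H](Cl)[C@H](O)C[C@H](O)[C@H](O)[C@H](O)[C@@H](C)/C(Cl)=C/C=C/C=C(C)/C=C/C=C/C(=O)O[C@@H]1C[C@@H](C(=O)O)CC[C@@H]1O | target

**Step count and risks**

Total: 22 steps. Longest linear sequence: 11 steps (1–5, 10–13, 21, 22).

Most likely to fail, step 9 (SOMO chlorination). The β-siloxy aldehyde can lose silanol through its enamine to give hepta-2,4-dienal, the medium is acidic and oxidising, and catalyst control must override the C19 centre. The fallback sets out from 15 and comes back at 18. Hydroxy ester 15 is converted with LDA (2.2 equiv, THF, −78 → −20 °C) into its chelated alkoxide–enolate dianion and chlorinated with hexachloroethane (Fráter–Seebach reaction, electrophile enters anti to the C19 substituent) to give methyl (2S,3S,4E)-2-chloro-3-hydroxyhept-4-enoate F1. Silylation with TBSOTf/2,6-lutidine gives methyl (2S,3S,4E)-3-(tert-butyldimethylsilyloxy)-2-chlorohept-4-enoate F2, and DIBAL-H at −78 °C gives 18.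

Second, step 10 (aldol). Aldehyde 18 has an acidic α-hydrogen next to a β-siloxy leaving group, and the lithium aldolate can close to an epoxide. The fallback sets out from 7 and comes back at 20. The addition and silylation of step 5 are repeated, but enol ether 10 is quenched with NBS in THF/H2O instead of acid, which gives (3R,4R,5S)-1-bromo-3-(tert-butyldimethylsilyloxy)-8,8-dimethoxy-5-methyl-4-(triethylsilyloxy)oct-6-yn-2-one F3. F3 and 18 are then joined with CrCl2 (LiI cat., THF, rt) in a chromium Reformatsky reaction: two single-electron transfers give the chromium(III) enolate by way of the α-keto radical, and the addition runs without base to give 20.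

Third, step 13 (hydrochlorination). The ynal may give E/Z mixtures or lose the C13 TES ether in acetic acid. The fallback sets out from 22 and comes back at 23. Luche reduction (NaBH4, CeCl3, MeOH, −40 °C) gives (4S,5R,6S,7S,9R,10R,11S,12E)-6,7,9,11-tetrakis(tert-butyldimethylsilyloxy)-10-chloro-4-methyl-5-(triethylsilyloxy)pentadec-12-en-2-yn-1-ol F4. Red-Al (THF, 0 °C) followed by NCS (−78 °C) gives (2Z,4R,5R,6S,7S,9R,10R,11S,12E)-6,7,9,11-tetrakis(tert-butyldimethylsilyloxy)-3,10-dichloro-4-methyl-5-(triethylsilyloxy)pentadeca-2,12-dien-1-ol F5; the propargylic alkoxide directs trans-hydroalumination so that aluminium, then chlorine, sits on C11 cis to the CH2OH group. MnO2 (CH2Cl2, rt) gives 23.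

**Further compounds**

F1 | step 9 | methyl (2S,3S,4E)-2-chloro-3-hydroxyhept-4-enoate | CC/C=C/[C@H](O)[C@H](Cl)C(=O)OC
F2 | step 9 | methyl (2S,3S,4E)-3-(tert-butyldimethylsilyloxy)-2-chlorohept-4-enoate | CC/C=C/[C@H](O[Si](C)(C)C(C)(C)C)[C@H](Cl)C(=O)OC
F3 | step 10 | (3R,4R,5S)-1-bromo-3-(tert-butyldimethylsilyloxy)-8,8-dimethoxy-5-methyl-4-(triethylsilyloxy)oct-6-yn-2-one | BrCC(=O)[C@H](O[Si](C)(C)C(C)(C)C)[C@H](O[Si](CC)(CC)CC)[C@@H](C)C#CC(OC)OC
F4 | step 13 | (4S,5R,6S,7S,9R,10R,11S,12E)-6,7,9,11-tetrakis(tert-butyldimethylsilyloxy)-10-chloro-4-methyl-5-(triethylsilyloxy)pentadec-12-en-2-yn-1-ol | CC/C=C/[C@H](O[Si](C)(C)C(C)(C)C)[C@H](Cl)[C@H](O[Si](C)(C)C(C)(C)C)C[C@H](O[Si](C)(C)C(C)(C)C)[C@H](O[Si](C)(C)C(C)(C)C)[C@H](O[Si](CC)(CC)CC)[C@@H](C)C#CCO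
F5 | step 13 | (2Z,4R,5R,6S,7S,9R,10R,11S,12E)-6,7,9,11-tetrakis(tert-butyldimethylsilyloxy)-3,10-dichloro-4-methyl-5-(triethylsilyloxy)pentadeca-2,12-dien-1-ol | CC/C=C/[C@H](O[Si](C)(C)C(C)(C)C)[C@H](Cl)[C@H](O[Si](C)(C)C(C)(C)C)C[C@H](O[Si](C)(C)C(C)(C)C)[C@H](O[Si](C)(C)C(C)(C)C)[C@H](O[Si](CC)(CC)CC)[C@@H](C)/C(Cl)=C/CO
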